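The cyclopentene ring is cut at its C3=C4 double bond. The feature exploited is the mirror symmetry of this ring: C2 and C5 (the acetoxy carbons) flank the quaternary carbinol C1, and the alkene carbons C3 and C4 only tie the two arms together, so the five carbons can be laid out as a chain whose ends are bridged by a sulfonyl group. A Ramberg–Bäcklund rearrangement of that six-membered sulfone forms the C3–C4 bond, expels SO2 and contracts thiane to cyclopentene in one operation, leaving the three oxygenated centres untouched. The precursor is a meso thiane 1,1-dioxide carrying the ketal-masked undecanoyl chain at C4 and methoxymethyl ethers on the oxygens at C3, C4 and C5 (thiane numbering).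

Key step: step 8

Assumption: the target is meso (acetoxy groups cis to each other and to the undecanoyl group, trans to the tertiary hydroxyl), so only relative configuration has to be controlled; decylmagnesium bromide is bought as its ether solution (1-bromodecane and Mg give the same reagent).

Design notes: dimethyl oxalate is used so that ester and ketal carry the same alkoxy group and no mixed esters arise. The sulfone also carries a MOM group on the tertiary oxygen, because a free tertiary alkoxide next to the α-bromo sulfone could open the ring by Grob-type fragmentation.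

Step 1
Reactants: 1 decylmagnesium bromide (1.0 M in Et2O); 2 dimethyl oxalate
Product: 3 methyl 2-oxododecanoate
Conditions: 1 added to 2 (1.5 equiv), THF–Et2O, −78 °C; aq NH4Cl at −78 °C
Reagents that add atoms: none
Why: Grignard mono-acylation with a dialkyl oxalate: the magnesium hemiketal formed at −78 °C does not collapse before the quench, so neither the new ketone nor the second ester meets the reagent.

Step 2
Reactants: 3 methyl 2-oxododecanoate
Product: 4 methyl 2,2-dimethoxydodecanoate
Conditions: HC(OMe)3, MeOH, H2SO4 (cat.), reflux; NaOMe quench before concentration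
Reagents that add atoms: trimethyl orthoformate, COC(OC)OC; methanol, CO
Why: Acid-catalysed ketalisation with orthoformate as dehydrating agent, which works well on the electrophilic carbonyl of an α-keto ester; with the methyl ester in methanol any ester exchange is degenerate.

Step 3
Reactants: 4 methyl 2,2-dimethoxydodecanoate; 5 vinylmagnesium bromide
Product: 7 3-(1,1-dimethoxyundecyl)penta-1,4-dien-3-ol, via vinyl ketone 6 (not isolated)
Conditions: 5 (3 equiv), THF, −78 → 0 °C; aq NH4Cl
Reagents that add atoms: none
Why: Double Grignard addition to an ester: loss of methoxide gives vinyl ketone 6, whose carbonyl, activated by magnesium chelation to the neighbouring ketal oxygens, should take the second hard vinyl nucleophile 1,2 to give the tertiary divinyl carbinol (no stereocentre).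

Step 4
Reactants: 7 3-(1,1-dimethoxyundecyl)penta-1,4-dien-3-ol
Product: 9 meso 2,2-dimethoxy-1,1-bis(oxiran-2-yl)dodecan-1-ol, via mono-epoxide 8 (not isolated)
Conditions: VO(acac)2 (10 mol %), t-BuOOH (in decane, 3 equiv), toluene, 40 °C
Reagents that add atoms: tert-butyl hydroperoxide, CC(C)(C)OO
Why: Hydroxyl-directed epoxidation by a vanadium alkyl peroxide bound to the tertiary alkoxide: in the favoured transition state the bulky ketal-bearing group points away from the alkene and the metal while the smaller second vinyl (later oxiranyl) group lies near the alkene CH, so each oxirane C–O bond should form erythro to the ketal chain, and doing this on both enantiotopic vinyl groups sets the two secondary centres and the pseudo-asymmetric central carbon of the meso bis-epoxide.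

Step 5
Reactants: 9 meso bis-epoxide; 10 sodium sulfide (as Na2S·9H2O)
Product: 12 meso 4-(1,1-dimethoxyundecyl)thiane-3,4,5-triol, via epoxy thiolate 11 (not isolated)
Conditions: Na2S·9H2O (1.2 equiv), EtOH–H2O (4:1), 0.01 M, rt → 50 °C
Reagents that add atoms: none
Why: Double SN2 epoxide opening by sulfide: the first attack is at a terminal CH2, and thiolate 11 should then close 6-endo at the other terminal CH2 because the 5-exo site is an oxirane carbon attached to the fully substituted carbinol carbon; the C–O stereocentres are not touched, so the 3,5-hydroxyls come out cis to each other and trans to the 4-hydroxyl.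

Step 6
Reactants: 12 meso 4-(1,1-dimethoxyundecyl)thiane-3,4,5-triol
Product: 14 meso 4-(1,1-dimethoxyundecyl)-3,4,5-trihydroxythiane 1,1-dioxide, via sulfoxide 13 (not isolated)
Conditions: (NH4)6Mo7O24·4H2O (10 mol %), 30% aq H2O2 (4 equiv), MeOH, 0 °C → rt
Reagents that add atoms: hydrogen peroxide, OO
Why: Molybdate-catalysed peroxide oxidation of a sulfide to the sulfone through sulfoxide 13; sulfur is the only oxidisable site now that no alkene is left, and methanol as solvent makes any exchange at the dimethyl ketal degenerate.

Step 7
Reactants: 14 meso 4-(1,1-dimethoxyundecyl)-3,4,5-trihydroxythiane 1,1-dioxide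
Product: 16 meso 4-(1,1-dimethoxyundecyl)-3,4,5-tris(methoxymethoxy)thiane 1,1-dioxide, via bis-MOM ether 15 (not isolated)
Conditions: MOMCl (10 equiv), i-Pr2NEt (15 equiv), NaI (0.2 equiv), ClCH2CH2Cl, 0 °C → 60 °C
Reagents that add atoms: chloromethyl methyl ether, COCCl
Why: O-Alkylation with an α-halo ether under amine base: the two secondary hydroxyls react first to give 15, and the hindered tertiary hydroxyl should follow on heating with the iodomethyl ether formed in situ; the amine is too weak to trigger retro-aldol or elimination at the β-hydroxy sulfone, and no stereocentre is involved.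

Step 8
Reactants: 16 meso 4-(1,1-dimethoxyundecyl)-3,4,5-tris(methoxymethoxy)thiane 1,1-dioxide
Product: 19 meso 4-(1,1-dimethoxyundecyl)-3,4,5-tris(methoxymethoxy)cyclopent-1-ene, via α-bromo sulfone 17 (not isolated), via episulfone 18 (not isolated)
Conditions: KOH/Al2O3, CBr2F2, t-BuOH–CH2Cl2, 0 °C → rt
Reagents that add atoms: none
Why: Ramberg–Bäcklund rearrangement in its one-pot form with in-situ halogenation: KOH deprotonates an α-CH2 of sulfone 16, the carbanion takes bromine from CBr2F2 to give 17, and deprotonation at the other α-carbon is followed by intramolecular displacement of bromide (1,3-elimination) to give the cis-fused episulfone 18, which loses SO2 to leave the alkene. The closest known reaction type is the same rearrangement of ether-protected polyhydroxylated thiane and thiepane 1,1-dioxides to cyclopentene and cyclohexene polyols. The carbocycle is closed in the 3-exo-tet step that joins the two α-carbons (C3 and C4 of the cyclopentene), so the five-membered ring exists as soon as 18 forms and the extrusion only turns the new single bond into the double bond, whose cis geometry is fixed by the ring. No stereocentre is made and the three oxygen-bearing centres carry no acidic hydrogen, so they should pass through unchanged; the transient centres at the α-carbons of 17 and 18 vanish in the alkene. The mirror plane of 16 makes the two α-positions equivalent, so there is no regiochemical issue; what the step needs is chemoselectivity for bromine transfer and closure over E1cB loss of a β-alkoxide from the sulfonyl carbanion, which the poor leaving-group ability of the acetal oxygens should secure. The MOM group on the tertiary oxygen removes the alkoxide that could otherwise break the ring C–C bond anti to the C–Br bond of 17.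

Step 9
Reactants: 19 meso 4-(1,1-dimethoxyundecyl)-3,4,5-tris(methoxymethoxy)cyclopent-1-ene
Product: 21 meso 1-(1,2,5-trihydroxycyclopent-3-en-1-yl)undecan-1-one, via bis-MOM hydroxy ketone 20 (not isolated)
Conditions: 6 M aq HCl–THF (1:2), rt → 40 °C
Reagents that add atoms: water, O
Why: Acid-catalysed acetal hydrolysis: the dimethyl ketal and the tertiary ether are expected to go first (leaving 20) and the two secondary formaldehyde acetals last, while the allylic C–O bonds next to the electron-poor quaternary carbon should resist ionisation, so all three stereocentres are kept.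

Step 10
Reactants: 21 meso 1-(1,2,5-trihydroxycyclopent-3-en-1-yl)undecan-1-one
Product: 23 meso 2-hydroxy-2-undecanoylcyclopent-4-ene-1,3-diyl diacetate (target), via monoacetate 22 (not isolated)
Conditions: Ac2O (3 equiv), pyridine, 0 °C → rt
Reagents that add atoms: acetic anhydride, CC(=O)OC(C)=O
Why: Esterification with an anhydride in pyridine: the two secondary allylic hydroxyls are acylated, while the tertiary hydroxyl, flanked by three substituted carbons and α to the ketone, should stay free without an acyl-transfer catalyst; no stereocentre is touched.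

Compound list
1 | decylmagnesium bromide | CCCCCCCCCC[Mg]Br | starting material
2 | dimethyl oxalate | COC(=O)C(=O)OC | starting material
3 | methyl 2-oxododecanoate | CCCCCCCCCCC(=O)C(=O)OC | intermediate
4 | methyl 2,2-dimethoxydodecanoate | CCCCCCCCCCC(OC)(OC)C(=O)OC | intermediate
5 | vinylmagnesium bromide | C=C[Mg]Br | starting material
6 | 4,4-dimethoxytetradec-1-en-3-one (vinyl ketone) | CCCCCCCCCCC(OC)(OC)C(=O)C=C | intermediate (not isolated)
7 | 3-(1,1-dimethoxyundecyl)penta-1,4-dien-3-ol | CCCCCCCCCCC(OC)(OC)C(O)(C=C)C=C | intermediate
8 | 4,4-dimethoxy-3-(oxiran-2-yl)tetradec-1-en-3-ol, racemic, oxirane C–O erythro to the ketal chain | CCCCCCCCCCC(OC)(OC)[C@@](O)([C@@H]1CO1)C=C | intermediate (not isolated)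
9 | meso 2,2-dimethoxy-1,1-bis(oxiran-2-yl)dodecan-1-ol, both oxirane C–O bonds erythro to the ketal chain | CCCCCCCCCCC(OC)(OC)[C@@](O)([C@@H]1CO1)[C@H]1CO1 | intermediate
10 | sodium sulfide (used as nonahydrate) | [Na+].[Na+].[S-2] | starting material
11 | 4,4-dimethoxy-3-(oxiran-2-yl)-1-sulfanyltetradecane-2,3-diol, racemic, present as its sodium thiolate | CCCCCCCCCCC(OC)(OC)[C@@](O)([C@@H](O)CS)[C@H]1CO1 | intermediate (not isolated)
12 | meso 4-(1,1-dimethoxyundecyl)thiane-3,4,5-triol, 3- and 5-OH cis to each other and trans to 4-OH | CCCCCCCCCCC(OC)(OC)[C@@]1(O)[C@@H](O)CSC[C@H]1O | intermediate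
13 | 4-(1,1-dimethoxyundecyl)-3,4,5-trihydroxythiane 1-oxide, configuration at sulfur not assigned | CCCCCCCCCCC(OC)(OC)[C@@]1(O)[C@@H](O)CS(=O)C[C@H]1O | intermediate (not isolated)
14 | meso 4-(1,1-dimethoxyundecyl)-3,4,5-trihydroxythiane 1,1-dioxide | CCCCCCCCCCC(OC)(OC)[C@@]1(O)[C@@H](O)CS(=O)(=O)C[C@H]1O | intermediate
15 | meso 4-(1,1-dimethoxyundecyl)-4-hydroxy-3,5-bis(methoxymethoxy)thiane 1,1-dioxide | CCCCCCCCCCC(OC)(OC)[C@@]1(O)[C@@H](OCOC)CS(=O)(=O)C[C@H]1OCOC | intermediate (not isolated)
16 | meso 4-(1,1-dimethoxyundecyl)-3,4,5-tris(methoxymethoxy)thiane 1,1-dioxide, 3- and 5-ethers cis to each other and trans to the 4-ether | CCCCCCCCCCC(OC)(OC)[C@@]1(OCOC)[C@@H](OCOC)CS(=O)(=O)C[C@H]1OCOC | intermediate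
17 | 2-bromo-4-(1,1-dimethoxyundecyl)-3,4,5-tris(methoxymethoxy)thiane 1,1-dioxide, racemic, bromine-bearing carbon epimerisable and not assigned | CCCCCCCCCCC(OC)(OC)[C@@]1(OCOC)[C@@H](OCOC)C(Br)S(=O)(=O)C[C@H]1OCOC | intermediate (not isolated)
18 | 3-(1,1-dimethoxyundecyl)-2,3,4-tris(methoxymethoxy)-6-thiabicyclo[3.1.0]hexane 6,6-dioxide, cis ring fusion, face of the SO2 bridge not assigned | CCCCCCCCCCC(OC)(OC)[C@@]1(OCOC)[C@@H](OCOC)C2C(S2(=O)=O)[C@H]1OCOC | intermediate (not isolated)
19 | meso 4-(1,1-dimethoxyundecyl)-3,4,5-tris(methoxymethoxy)cyclopent-1-ene, 3- and 5-ethers cis to each other and trans to the 4-ether | CCCCCCCCCCC(OC)(OC)[C@@]1(OCOC)[C@@H](OCOC)C=C[C@H]1OCOC | intermediate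
20 | meso 1-[1-hydroxy-2,5-bis(methoxymethoxy)cyclopent-3-en-1-yl]undecan-1-one | CCCCCCCCCCC(=O)[C@@]1(O)[C@@H](OCOC)C=C[C@H]1OCOC | intermediate (not isolated)
21 | meso 1-(1,2,5-trihydroxycyclopent-3-en-1-yl)undecan-1-one, secondary hydroxyls cis to each other and to the acyl group | CCCCCCCCCCC(=O)[C@@]1(O)[C@@H](O)C=C[C@H]1O | intermediate
22 | 2,3-dihydroxy-2-undecanoylcyclopent-4-en-1-yl acetate, racemic | CCCCCCCCCCC(=O)[C@@]1(O)[C@@H](OC(C)=O)C=C[C@H]1O | intermediate (not isolated)
23 | meso 2-hydroxy-2-undecanoylcyclopent-4-ene-1,3-diyl diacetate, acetoxy groups cis to each other and to the acyl group, trans to the hydroxyl | CCCCCCCCCCC(=O)[C@@]1(O)[C@@H](OC(C)=O)C=C[C@H]1OC(C)=O | target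

Total step count: 10. Longest linear sequence: 10 steps (1 and 2 to 23).

Steps most likely to fail

Step 8. After α-deprotonation, β-elimination of a methoxymethoxide (E1cB) to a cyclic vinyl sulfone may outrun bromine transfer and closure. Fallback (ring closure by alkene metathesis instead of sulfur extrusion): it sets out from bis-epoxide 9. Excess dimethylsulfonium methylide (Me3S+ I−, n-BuLi, THF, −10 °C → rt, kept cold so that attack at the terminal carbons outpaces Payne migration of the tertiary alkoxide) turns each terminal oxirane into a one-carbon-longer allylic alcohol. This should give meso 4-(1,1-dimethoxyundecyl)hepta-1,6-diene-3,4,5-triol F1 with the carbinol configurations unchanged. Ring-closing metathesis with the second-generation Grubbs catalyst, (H2IMes)(PCy3)Cl2Ru=CHPh, in CH2Cl2 at 40 °C would form the same C=C bond with loss of ethylene and give meso 1-(1,1-dimethoxyundecyl)cyclopent-3-ene-1,2,5-triol F2. Hydrolysis of the ketal (1 M aq HCl, THF, rt) comes back to the route at 21.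

Step 4. Facial selectivity in one or both oxygen transfers may be poor, or reversed if the ketal oxygens bind the metal, so that 9 is accompanied by its racemic and second meso diastereomers. Fallback (stereoconvergent: the secondary carbinols are set on the five-membered ring under the control of the quaternary carbon): it sets out from 9 as obtained, that is as a stereoisomer mixture. The mixture is taken by the operations of the preceding fallback through the diene triol F1 and the cyclopentene triol F2, both as mixtures of isomers at the secondary carbinols. MnO2 (CH2Cl2, rt) then oxidises both allylic alcohols to the achiral 2-(1,1-dimethoxyundecyl)-2-hydroxycyclopent-4-ene-1,3-dione F3, in which all isomers converge. Luche reduction (NaBH4, CeCl3·7H2O, MeOH, −78 °C) should deliver hydride to both carbonyls from the face of the small hydroxyl, anti to the bulky ketal substituent. That returns F2 as the single meso isomer with both new hydroxyls trans to the tertiary one, and ketal hydrolysis as above comes back to the route at 21.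

Step 5. The second epoxide opening may take the wrong regiochemical course (5-exo attack at the internal oxirane carbon, giving a thiolane), or chains may grow intermolecularly. Fallback (sulfur introduced by double displacement on a dibromide, so that no epoxide is present at ring closure): it sets out from 9. LiBr and AcOH in THF open both oxiranes at CH2 to give meso 1,5-dibromo-3-(1,1-dimethoxyundecyl)pentane-2,3,4-triol F4. MOMCl and i-Pr2NEt (CH2Cl2, 0 °C → rt) protect the two secondary hydroxyls, so that base cannot re-form the epoxides, giving meso 1,5-dibromo-3-(1,1-dimethoxyundecyl)-2,4-bis(methoxymethoxy)pentan-3-ol F5. Na2S·9H2O in DMF closes the ring by two SN2 displacements at primary carbons, the second one 6-exo-tet, to give meso 4-(1,1-dimethoxyundecyl)-3,5-bis(methoxymethoxy)thian-4-ol F6. Oxidation under the conditions of step 6 comes back to the route at 15, which takes its third MOM group under the conditions of step 7 to give 16.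

Further compounds
F1 | step 8 | meso 4-(1,1-dimethoxyundecyl)hepta-1,6-diene-3,4,5-triol | CCCCCCCCCCC(OC)(OC)[C@@](O)([C@@H](O)C=C)[C@H](O)C=C
F2 | step 8 | meso 1-(1,1-dimethoxyundecyl)cyclopent-3-ene-1,2,5-triol | CCCCCCCCCCC(OC)(OC)[C@@]1(O)[C@@H](O)C=C[C@H]1O
F3 | step 4 | 2-(1,1-dimethoxyundecyl)-2-hydroxycyclopent-4-ene-1,3-dione | CCCCCCCCCCC(OC)(OC)C1(O)C(=O)C=CC1=O
F4 | step 5 | meso 1,5-dibromo-3-(1,1-dimethoxyundecyl)pentane-2,3,4-triol | CCCCCCCCCCC(OC)(OC)[C@@](O)([C@@H](O)CBr)[C@H](O)CBr
F5 | step 5 | meso 1,5-dibromo-3-(1,1-dimethoxyundecyl)-2,4-bis(methoxymethoxy)pentan-3-ol | CCCCCCCCCCC(OC)(OC)[C@@](O)([C@@H](OCOC)CBr)[C@H](OCOC)CBr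
F6 | step 5 | meso 4-(1,1-dimethoxyundecyl)-3,5-bis(methoxymethoxy)thian-4-ol | CCCCCCCCCCC(OC)(OC)[C@@]1(O)[C@@H](OCOC)CSC[C@H]1OCOC
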